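Numbering: ring C1 (CH2), C2 (C=O), C3/C4 (epoxide, C15H3 on C4), C5 (OAc), C6 (lactone O), C7, C8 (OAc), C9 (O-2-methylbutanoyl), C10 (=C14H2); lactone C11 (=C13H2), C12 (C=O).
Enabling feature: C12 and C8 are 1,4-dioxygenated across the C11–C7 bond, O6 sits next to C7, and C4 and C8 both bear oxygen. C4–C8 plus one oxygen can therefore be tied into a six-membered dihydropyran (a glycal) whose enol ether C7=C8 is nucleophilic at C7, while O6 carries C11 as an electrophilic metal carbene (polarity reversal of an ester α-carbon).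
Retrosynthetic cuts, in order: C2 ketone, C3/C4 epoxide and C13 methylene (adjustments); C3=C4 (metathesis); C1–C2 (allylation of acrolein); C8–C9 (alkoxyallylboration); C8–C11 re-made as a cyclopropane bond; C11–C7 (carbene); back to D-glucal.
Forward order: the temporary dihydropyran comes from D-glucal; the γ-lactone and a cyclopropane form in one step; acid then unravels cyclopropane and pyran by strain release to an acyclic C4 ketone/C8 aldehyde; C9–C10–C1 and then C2–C3 are added; the ten-membered ring closes last.
Stereochemistry: C5 and C6 from D-glucal; C7 by tethered delivery cis to O6; C8 and C9 from the Ipc2B reagent; temporary C2 from a chiral chromium catalyst; C3 and C4 by hydroxyl-directed epoxidation of the Z-alkene; side chain from (R)-2-methylbutanoic acid. The phosphonate on C11 is the latent C13 methylene.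

Key step: step 6

Assumption: (R)-2-methylbutanoic acid (20) is bought as the single enantiomer; the other starting materials are catalogue compounds.
Remark: C11 of the α-phosphono lactones 10–25 is configurationally labile; it is drawn trans to the C7–C8 bond and ceases to be a stereocentre in step 17.

Step 1
Reactants: 1 D-glucal
Product: 2 6-deoxy-6-iodo-D-glucal
Conditions: PPh3, I2, imidazole (one equivalent of reagent), THF, 0 °C
Reagents that add atoms: iodine, II
Why: Garegg–Samuelsson (Appel-type) iodination: with one equivalent of reagent the oxyphosphonium salt should form at the only primary hydroxyl and be displaced by iodide in an SN2 step that touches no stereocentre.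

Step 2
Reactants: 2 6-deoxy-6-iodo-D-glucal; 3 diethylphosphonoacetic acid
Product: 4 6-deoxy-3-O-[(diethoxyphosphoryl)acetyl]-6-iodo-D-glucal
Conditions: DCC, DMAP (cat.), CH2Cl2, −20 °C
Reagents that add atoms: none
Why: Steglich esterification: the allylic O3 hydroxyl of a 6-substituted glucal (the future C6–O) is the more reactive of the two secondary hydroxyls, as in the known selective 3-O-acylations and 3-O-silylations of glucals, so one equivalent of 3 at low temperature should give the 3-ester.

Step 3
Reactants: 4 6-deoxy-3-O-[(diethoxyphosphoryl)acetyl]-6-iodo-D-glucal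
Product: 5 4-O-acetyl-6-deoxy-3-O-[(diethoxyphosphoryl)acetyl]-6-iodo-D-glucal
Conditions: Ac2O, pyridine, CH2Cl2, 0 °C to rt
Reagents that add atoms: acetic anhydride, CC(=O)OC(C)=O
Why: Pyridine-mediated acetylation puts the final C5 acetate in place at once and makes the neighbouring C5–H bond a poor site for carbene insertion.

Step 4
Reactants: 5 4-O-acetyl-6-deoxy-3-O-[(diethoxyphosphoryl)acetyl]-6-iodo-D-glucal
Product: 6 5-methylene glycal (endocyclic enol ether C7=C8 and exocyclic enol ether C4=C15 on one ring oxygen)
Conditions: AgF, pyridine, rt, dark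
Reagents that add atoms: none
Why: Silver-fluoride dehydroiodination (E2, the standard entry to hex-5-enopyranosides) turns C4 into an enol-ether carbon so that the ring oxygen can later leave C4 by mere hydrolysis, and the sugar C5 stereocentre is given up on purpose because C4 is reset in step 18.

Step 5
Reactants: 6 5-methylene glycal
Product: 7 α-diazo(diethoxyphosphoryl)acetate of the 5-methylene glycal
Conditions: 4-acetamidobenzenesulfonyl azide, DBU, MeCN, 0 °C
Reagents that add atoms: 4-acetamidobenzenesulfonyl azide, CC(=O)Nc1ccc(cc1)S(=O)(=O)N=[N+]=[N-]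
Why: Regitz diazo transfer onto the doubly activated methylene of a phosphonoacetate, in a basic medium that leaves both enol ethers and the acetate alone.

Step 6
Reactants: 7 α-diazo(diethoxyphosphoryl)acetate of the 5-methylene glycal
Product: 8 tricyclic cyclopropane (C11 bonded to C7 and C8 on the O6 face of the pyran; γ-lactone C11–C12–O–C6–C7; phosphonate exo; C4=C15 retained)
Conditions: Rh2(O2CC7H15)4 (2 mol %), toluene, 80 °C, slow addition of 7 (high dilution)
Reagents that add atoms: none
Why: Loss of N2 gives an electrophilic rhodium carbene at C11, which is attacked by C7, the nucleophilic β-carbon of the endocyclic enol ether, while positive charge builds up on C8 next to the ring oxygen, and collapse of the C11–Rh bond onto C8 then closes the cyclopropane. The closest known reaction type is the intramolecular cyclopropanation of allyl and glycal-derived diazoacetates and of allyl diazophosphonoacetates to 3-oxabicyclo[3.1.0]hexan-2-ones. The γ-lactone (C11, C12, O, C6, C7) closes in a 5-exo-trig sense on C7=C8 and the three-membered ring (C7, C8, C11) by the following 3-exo closure onto the oxocarbenium carbon. C7, C8 and C11 are all fixed by the three-atom tether, which can reach only the pyran face that carries O6, so C11 ends up cis to the C6–O bond, and because C5 and C8 are held in the same six-membered ring the otherwise disfavoured cis relation of C5 and C8 on the lactone results. The step needs chemoselectivity for C7=C8 over the exocyclic C4=C15 enol ether, the C5–H bond and the phosphonate OCH2 groups: first-bond formation at C7 runs through a five-membered transition state whereas the nucleophilic terminus C15 would need a seven-membered one, and C5–H is deactivated by its acetate. Slow addition at high dilution suppresses intermolecular attack of a second molecule at C15.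

Step 7
Reactants: 8 tricyclic cyclopropane
Product: 10 acyclic C4-methyl-ketone C8-aldehyde α-phosphono-γ-lactone, via cyclopropanol 9 (not isolated)
Conditions: PPTS (cat.), THF–H2O, 0 °C to rt; crude 10 used at once
Reagents that add atoms: water, O
Why: Enol-ether hydrolysis followed by strain-release opening of a donor–acceptor cyclopropanol: protonation at C15 and addition of water at C4 release the methyl ketone and cyclopropanol 9, whose C8–C11 bond, flanked by the oxygen donor and the lactone and phosphonate acceptors, breaks in a retro-aldol sense to the C8 aldehyde and a stabilised C11 carbanion that is protonated, while C5, C6 and C7 are untouched.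

Step 8
Reactants: 11 2-methylenepropane-1,3-diol
Product: 12 2-methylenepropane-1,3-diol bis(methoxymethyl) ether
Conditions: MOMCl, i-Pr2NEt, CH2Cl2, 0 °C to rt
Reagents that add atoms: chloromethyl methyl ether, COCCl
Why: Standard O-alkylation to the bis(methoxymethyl) ether, whose twofold symmetry means that later lithiation at either OCH2 group gives one and the same allyl anion.

Step 9
Reactants: 10 acyclic C4-methyl-ketone C8-aldehyde α-phosphono-γ-lactone; 12 2-methylenepropane-1,3-diol bis(methoxymethyl) ether
Product: 15 syn C8-hydroxy C9-methoxymethoxy adduct bearing C10(=C14H2)–C1H2OMOM, via allylborane 13 (not isolated), via borinate 14 (not isolated)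
Conditions: 12, s-BuLi, THF, −78 °C; (−)-Ipc2BOMe; BF3·OEt2; then 10, −78 °C; pH 7 buffer, 30 % H2O2, MeOH, 0 °C
Reagents that add atoms: (−)-B-methoxydiisopinocampheylborane, COB([C@@H]1C[C@@H]2C[C@H]([C@H]1C)C2(C)C)[C@@H]1C[C@@H]2C[C@H]([C@H]1C)C2(C)C (its boron and isopinocampheyl groups stay only in 13 and 14)
Why: Brown γ-alkoxyallylboration: lithiation of 12 next to oxygen gives the chelated allyl anion whose alkoxy group is cis to the CH2–metal arm, borane 13 adds through a chair transition state so that this geometry gives the syn C8/C9 relation, the isopinocampheyl groups derived from (+)-α-pinene select the aldehyde face that leads to (8R,9R), and at −78 °C the neutral reagent should take the aldehyde well ahead of the methyl ketone without enolising the β-acyloxy aldehyde.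

Step 10
Reactants: 15 syn C8-hydroxy C9-methoxymethoxy adduct
Product: 16 C5,C8-diacetate C4 methyl ketone
Conditions: Ac2O, pyridine, DMAP (cat.), CH2Cl2, 0 °C
Reagents that add atoms: acetic anhydride, CC(=O)OC(C)=O
Why: Acetylation of the only free hydroxyl installs the final C8 acetate and removes the risk of translactonisation from O6 to O8.

Step 11
Reactants: 16 C5,C8-diacetate C4 methyl ketone
Product: 17 C4 isopropenyl compound (C4(=C3H2)C15H3)
Conditions: Zn, CH2Br2, TiCl4 (pre-formed reagent), THF–CH2Cl2, 0 °C to rt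
Reagents that add atoms: dibromomethane, BrCBr
Why: Takai–Lombardo methylenation: the non-basic gem-dimetallic reagent converts ketones but not esters, lactones or phosphonates and so avoids β-elimination of the C6 carboxylate from the enolisable ketone.

Step 12
Reactants: 17 C4 isopropenyl compound
Product: 18 C9,C1-diol
Conditions: ZnBr2, n-PrSH, CH2Cl2, 0 °C
Reagents that add atoms: none
Why: Lewis-acid/thiol cleavage of methoxymethyl ethers by thioacetal exchange, mild enough for the acetates, the lactone and the two 1,1-disubstituted alkenes.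

Step 13
Reactants: 18 C9,C1-diol
Product: 19 C1 allylic chloride with free C9 hydroxyl
Conditions: PPh3, CCl4 (one equivalent of reagent), CH2Cl2, 0 °C to rt
Reagents that add atoms: tetrachloromethane, ClC(Cl)(Cl)Cl
Why: Appel chlorination: with one equivalent of reagent the unhindered primary allylic alcohol should react ahead of the secondary C9 hydroxyl, which is flanked by C8 and C10, and SN2 displacement gives the unrearranged chloride.

Step 14
Reactants: 19 C1 allylic chloride with free C9 hydroxyl; 20 (R)-2-methylbutanoic acid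
Product: 21 C9 (R)-2-methylbutanoate allylic chloride
Conditions: EDC, DMAP (cat.), CH2Cl2, 0 °C
Reagents that add atoms: none
Why: Steglich esterification of the only free hydroxyl brings in the side-chain stereocentre from 20, a simple α-branched alkanoic acid not being expected to racemise under carbodiimide activation.

Step 15
Reactants: 21 C9 (R)-2-methylbutanoate allylic chloride; 22 acrolein
Product: 24 (2R)-vinyl carbinol, via trimethylsilyl ether 23 (not isolated)
Conditions: CrCl2 (10 mol %), enantiopure 1,8-bis(4-isopropyl-4,5-dihydrooxazol-2-yl)-3,6-diphenylcarbazole (antipode chosen for Re-face addition), i-Pr2NEt (cat.), Mn, TMSCl, THF, rt; then aq. citric acid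
Reagents that add atoms: chlorotrimethylsilane, C[Si](C)(C)Cl (its silyl group stays only in 23)
Why: Catalytic asymmetric Nozaki–Hiyama allylation: divalent chromium (regenerated by Mn, released from the alkoxide by TMSCl) turns the allylic chloride into a 2-substituted allylchromium reagent whose two CH2 termini are equivalent, so that α- and γ-attack give the same skeleton, it adds 1,2 to acrolein and spares the esters, and the tridentate ligand directs it to the Re face to set the temporary (2R)-carbinol.

Step 16
Reactants: 24 (2R)-vinyl carbinol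
Product: 25 ten-membered (Z)-C3=C4 allylic alcohol, α-phosphono lactone
Conditions: second-generation Hoveyda–Grubbs catalyst (10 mol %), 1,4-benzoquinone (cat.), toluene (high dilution), 80 °C
Reagents that add atoms: none
Why: Ring-closing metathesis: the catalyst loads on the monosubstituted C3 vinyl group and closes onto the isopropenyl group (C10=C14 could only give a cyclobutene), a closure type known for ten-membered carbocycles with a trisubstituted alkene, and the cis-fused lactone together with ring strain should favour the Z (ring-cis) alkene.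

Step 17
Reactants: 25 ten-membered (Z)-C3=C4 allylic alcohol, α-phosphono lactone
Product: 26 α-methylene-γ-lactone allylic alcohol
Conditions: paraformaldehyde, LiCl, DBU, MeCN, 0 °C
Reagents that add atoms: formaldehyde (from paraformaldehyde), C=O
Why: Horner–Wadsworth–Emmons olefination under Masamune–Roush conditions: the acidic α-phosphono lactone is deprotonated by LiCl/DBU and condenses with formaldehyde to unveil C11=C13 without harming the esters, and it is done before C2 becomes a ketone so that C10=C14 cannot move into conjugation.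

Step 18
Reactants: 26 α-methylene-γ-lactone allylic alcohol
Product: 27 (2R,3S,4S)-epoxy alcohol
Conditions: mCPBA, CH2Cl2, 0 °C
Reagents that add atoms: 3-chloroperbenzoic acid, O=C(OO)c1cccc(Cl)c1
Why: Henbest-type hydroxyl-directed epoxidation: with C2–H eclipsing the Z-alkene to minimise A(1,3) strain the (2R)-hydroxyl lies on the outer face that also carries O5 (the ring bonds C1–C2 and C5–C6 lie on the other), so the hydrogen-bonded peracid should deliver oxygen syn-stereospecifically to that face to give (3S,4S), while the electron-poor C11=C13 and the undirected, ester-flanked C10=C14 react more slowly.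

Step 19
Reactants: 27 (2R,3S,4S)-epoxy alcohol
Product: 28 CNP0256300.1
Conditions: Dess–Martin periodinane, CH2Cl2, 0 °C to rt
Reagents that add atoms: none
Why: Dess–Martin oxidation of the epoxy alcohol under near-neutral conditions gives the α,β-epoxy ketone without epimerisation, epoxide opening or migration of the β,γ-double bond.

Compound list
1 | D-glucal (1,5-anhydro-2-deoxy-D-arabino-hex-1-enitol) | OC[C@H]1OC=C[C@@H](O)[C@@H]1O | starting material
2 | 6-deoxy-6-iodo-D-glucal | IC[C@H]1OC=C[C@@H](O)[C@@H]1O | intermediate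
3 | diethylphosphonoacetic acid | CCOP(=O)(CC(=O)O)OCC | starting material
4 | 6-deoxy-3-O-[(diethoxyphosphoryl)acetyl]-6-iodo-D-glucal | IC[C@H]1OC=C[C@@H](OC(=O)CP(=O)(OCC)OCC)[C@@H]1O | intermediate
5 | 4-O-acetyl-6-deoxy-3-O-[(diethoxyphosphoryl)acetyl]-6-iodo-D-glucal | IC[C@H]1OC=C[C@@H](OC(=O)CP(=O)(OCC)OCC)[C@@H]1OC(C)=O | intermediate
6 | 5-methylene glycal: 4-O-acetyl-1,5-anhydro-2,6-dideoxy-3-O-[(diethoxyphosphoryl)acetyl]-D-threo-hexa-1,5-dienitol | C=C1OC=C[C@@H](OC(=O)CP(=O)(OCC)OCC)[C@@H]1OC(C)=O | intermediate
7 | α-diazo(diethoxyphosphoryl)acetate of the 5-methylene glycal | C=C1OC=C[C@@H](OC(=O)C(=[N+]=[N-])P(=O)(OCC)OCC)[C@@H]1OC(C)=O | intermediate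
8 | tricyclic cyclopropane: 2-oxabicyclo[4.1.0]heptane (C7, C8, C11) fused to the γ-lactone on the O6 face, phosphonate exo, C4=C15 retained | C=C1O[C@@H]2[C@@H]3[C@@H](OC(=O)[C@]23P(=O)(OCC)OCC)[C@@H]1OC(C)=O | intermediate
9 | C8 cyclopropanol with freed C4 methyl ketone | CC(=O)[C@@H](OC(C)=O)[C@@H]1OC(=O)[C@]2(P(=O)(OCC)OCC)[C@H](O)[C@H]12 | intermediate
10 | C4 methyl ketone/C8 aldehyde, cis-β,γ-disubstituted α-phosphono-γ-lactone (C5, C6, C7 as in 28) | CC(=O)[C@@H](OC(C)=O)[C@@H]1OC(=O)[C@@H](P(=O)(OCC)OCC)[C@@H]1C=O | intermediate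
11 | 2-methylenepropane-1,3-diol | C=C(CO)CO | starting material
12 | 2-methylenepropane-1,3-diol bis(methoxymethyl) ether | C=C(COCOC)COCOC | intermediate
13 | [3-(methoxymethoxy)-2-(methoxymethoxymethyl)allyl]diisopinocampheylborane, alkoxy group cis to the CH2B arm | COCO/C=C(/COCOC)CB([C@@H]1C[C@@H]2C[C@H]([C@H]1C)C2(C)C)[C@@H]1C[C@@H]2C[C@H]([C@H]1C)C2(C)C | intermediate
14 | C8 O-diisopinocampheylborinate of 15 | CC(=O)[C@@H](OC(C)=O)[C@@H]1OC(=O)[C@@H](P(=O)(OCC)OCC)[C@@H]1[C@@H](OB([C@@H]2C[C@@H]3C[C@H]([C@H]2C)C3(C)C)[C@@H]2C[C@@H]3C[C@H]([C@H]2C)C3(C)C)[C@H](OCOC)C(=C)COCOC | intermediate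
15 | (8R,9R)-syn C8 alcohol, C9 and C1 OMOM, C10=C14H2, C4 ketone | CC(=O)[C@@H](OC(C)=O)[C@@H]1OC(=O)[C@@H](P(=O)(OCC)OCC)[C@@H]1[C@@H](O)[C@H](OCOC)C(=C)COCOC | intermediate
16 | C5,C8-diacetate C4 methyl ketone | CC(=O)[C@@H](OC(C)=O)[C@@H]1OC(=O)[C@@H](P(=O)(OCC)OCC)[C@@H]1[C@@H](OC(C)=O)[C@H](OCOC)C(=C)COCOC | intermediate
17 | C4 isopropenyl compound | CC(=C)[C@@H](OC(C)=O)[C@@H]1OC(=O)[C@@H](P(=O)(OCC)OCC)[C@@H]1[C@@H](OC(C)=O)[C@H](OCOC)C(=C)COCOC | intermediate
18 | C9,C1-diol | CC(=C)[C@@H](OC(C)=O)[C@@H]1OC(=O)[C@@H](P(=O)(OCC)OCC)[C@@H]1[C@@H](OC(C)=O)[C@H](O)C(=C)CO | intermediate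
19 | C1 allylic chloride, C9 hydroxyl free | CC(=C)[C@@H](OC(C)=O)[C@@H]1OC(=O)[C@@H](P(=O)(OCC)OCC)[C@@H]1[C@@H](OC(C)=O)[C@H](O)C(=C)CCl | intermediate
20 | (R)-2-methylbutanoic acid | CC[C@@H](C)C(=O)O | starting material
21 | C9 (R)-2-methylbutanoate allylic chloride | CC(=C)[C@@H](OC(C)=O)[C@@H]1OC(=O)[C@@H](P(=O)(OCC)OCC)[C@@H]1[C@@H](OC(C)=O)[C@H](OC(=O)[C@H](C)CC)C(=C)CCl | intermediate
22 | acrolein | C=CC=O | starting material
23 | (2R)-vinyl carbinol trimethylsilyl ether | CC(=C)[C@@H](OC(C)=O)[C@@H]1OC(=O)[C@@H](P(=O)(OCC)OCC)[C@@H]1[C@@H](OC(C)=O)[C@H](OC(=O)[C@H](C)CC)C(=C)C[C@@H](O[Si](C)(C)C)C=C | intermediate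
24 | (2R)-vinyl carbinol (metathesis precursor) | CC(=C)[C@@H](OC(C)=O)[C@@H]1OC(=O)[C@@H](P(=O)(OCC)OCC)[C@@H]1[C@@H](OC(C)=O)[C@H](OC(=O)[C@H](C)CC)C(=C)C[C@@H](O)C=C | intermediate
25 | ten-membered ring, (Z)-C3=C4, (2R)-OH, α-phosphono lactone | CCOP(=O)(OCC)[C@@H]1C(=O)O[C@@H]2[C@H]1[C@@H](OC(C)=O)[C@H](OC(=O)[C@H](C)CC)C(=C)C[C@@H](O)/C=C(/C)[C@H]2OC(C)=O | intermediate
26 | α-methylene-γ-lactone, (Z)-C3=C4, (2R)-OH | C=C1C(=O)O[C@@H]2[C@H]1[C@@H](OC(C)=O)[C@H](OC(=O)[C@H](C)CC)C(=C)C[C@@H](O)/C=C(/C)[C@H]2OC(C)=O | intermediate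
27 | (2R,3S,4S)-epoxy alcohol | C=C1C(=O)O[C@@H]2[C@H]1[C@@H](OC(C)=O)[C@H](OC(=O)[C@H](C)CC)C(=C)C[C@@H](O)[C@@H]1O[C@]1(C)[C@H]2OC(C)=O | intermediate
28 | CNP0256300.1, (3R,4R,5S,6R,7R,8R,9R,2'R) in the numbering used here | C=C1C(=O)O[C@@H]2[C@H]1[C@@H](OC(C)=O)[C@H](OC(=O)[C@H](C)CC)C(=C)CC(=O)[C@@H]1O[C@]1(C)[C@H]2OC(C)=O | target

Total step count: 19. Longest linear sequence: 18 (steps 1–7 and 9–19, from D-glucal).

Steps most likely to fail

Step 6. The carbene may be consumed by the exocyclic enol ether of the same or a second molecule, or by insertion into a phosphonate OCH2 group. The bis(enol ether) may also ionise at the allylic C6 ester on heating before cyclopropanation takes place. The fallback keeps the carbene event but replaces the self-dismantling template by a saturated one that is taken apart by thiolysis and oxidation; it sets out from 5 and comes back at 10. Bu3SnH/AIBN (toluene, 80 °C) removes the iodine to give the 6-deoxy glycal diester F1. Regitz transfer as in step 5 gives the diazo ester F2. The same rhodium-carbene cyclopropanation, now on a substrate with a single C=C bond, gives the saturated-template cyclopropane F3. Propane-1,3-dithiol/BF3·OEt2 (CH2Cl2, −40 °C) opens the donor–acceptor cyclopropane and then the thioglycoside to the C8 dithiane C4 alcohol F4. Dess–Martin oxidation gives the C8 dithiane C4 methyl ketone F5, and PhI(O2CCF3)2 in aqueous MeCN frees aldehyde 10.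

Step 9. Lithiation of 12 may be incomplete, or the hindered 2-substituted allylborane may add so slowly that β-elimination of the C6 carboxylate or epimerisation at C7 of aldehyde 10 overtakes the addition. Facial control may also be eroded by the substrate. The fallback builds C8–C9 by an aldol reaction and makes C10=C14 afterwards; it sets out from 10 and comes back at 18. The (Z)-boron enolate of commercial 1,3-bis(tert-butyldimethylsilyloxy)propan-2-one (n-Bu2BOTf, i-Pr2NEt, CH2Cl2, −78 °C; buffered H2O2 work-up) should give the syn aldol adduct F6, with the aldehyde face set by the Felkin–Anh preference. Acetylation gives the C8 acetate diketone F7. One Takai–Lombardo reaction methylenates both the C4 and the C10 ketone to give the bis(methylene) bis(silyl ether) F8. HF·pyridine (THF, 0 °C) then gives diol 18.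

Step 16. Closure onto the hindered isopropenyl group may lose out to oligomerisation, to catalyst decay through the allylic alcohol, or to formation of the ring-trans alkene. The fallback makes the Z-alkene first and closes the ring at C1–C2 instead; it sets out from 16 and comes back at 25. (Iodomethyl)triphenylphosphonium iodide/NaHMDS (THF, −78 °C) effects a Stork–Zhao-type olefination, in which α-oxygenated methyl ketones place the new substituent cis to the oxygenated carbon, and gives the (Z)-vinyl iodide F9. Pd(PPh3)4, CO and Bu3SnH (formylation with retention of geometry) give the (Z)-enal F10. Me2BBr (CH2Cl2, −78 °C) removes both methoxymethyl groups to give the enal diol F11. Appel chlorination as in step 13 gives the enal allylic chloride F12, and Steglich acylation with 20 gives the enal ester chloride F13. CrCl2 (THF, high dilution; intramolecular Nozaki–Hiyama allylation, a closure type known for ten-membered carbocycles) then forms C1–C2 to give 25, the C2 epimer being set by the macrocyclic transition state.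

Further compounds
F1 | step 6 | 4-O-acetyl-6-deoxy-3-O-[(diethoxyphosphoryl)acetyl]-D-glucal | C[C@H]1OC=C[C@@H](OC(=O)CP(=O)(OCC)OCC)[C@@H]1OC(C)=O
F2 | step 6 | α-diazo(diethoxyphosphoryl)acetate of the 6-deoxy glycal | C[C@H]1OC=C[C@@H](OC(=O)C(=[N+]=[N-])P(=O)(OCC)OCC)[C@@H]1OC(C)=O
F3 | step 6 | cyclopropane-fused lactone on the saturated 6-deoxy pyran | C[C@H]1O[C@@H]2[C@@H]3[C@@H](OC(=O)[C@]23P(=O)(OCC)OCC)[C@@H]1OC(C)=O
F4 | step 6 | C8 1,3-dithiane C4 alcohol | C[C@@H](O)[C@@H](OC(C)=O)[C@@H]1OC(=O)[C@@H](P(=O)(OCC)OCC)[C@@H]1C1SCCCS1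
F5 | step 6 | C8 1,3-dithiane C4 methyl ketone | CC(=O)[C@@H](OC(C)=O)[C@@H]1OC(=O)[C@@H](P(=O)(OCC)OCC)[C@@H]1C1SCCCS1
F6 | step 9 | syn aldol adduct (C8 OH, C9 and C1 OTBS, C10 ketone) | CC(=O)[C@@H](OC(C)=O)[C@@H]1OC(=O)[C@@H](P(=O)(OCC)OCC)[C@@H]1[C@@H](O)[C@H](O[Si](C)(C)C(C)(C)C)C(=O)CO[Si](C)(C)C(C)(C)C
F7 | step 9 | C8 acetate C4,C10-diketone | CC(=O)[C@@H](OC(C)=O)[C@@H]1OC(=O)[C@@H](P(=O)(OCC)OCC)[C@@H]1[C@@H](OC(C)=O)[C@H](O[Si](C)(C)C(C)(C)C)C(=O)CO[Si](C)(C)C(C)(C)C
F8 | step 9 | bis(methylene) bis(silyl ether) | CC(=C)[C@@H](OC(C)=O)[C@@H]1OC(=O)[C@@H](P(=O)(OCC)OCC)[C@@H]1[C@@H](OC(C)=O)[C@H](O[Si](C)(C)C(C)(C)C)C(=C)CO[Si](C)(C)C(C)(C)C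
F9 | step 16 | (Z)-C3 vinyl iodide | I/C=C(/C)[C@@H](OC(C)=O)[C@@H]1OC(=O)[C@@H](P(=O)(OCC)OCC)[C@@H]1[C@@H](OC(C)=O)[C@H](OCOC)C(=C)COCOC
F10 | step 16 | (Z)-enal, C9 and C1 OMOM | O=C/C=C(/C)[C@@H](OC(C)=O)[C@@H]1OC(=O)[C@@H](P(=O)(OCC)OCC)[C@@H]1[C@@H](OC(C)=O)[C@H](OCOC)C(=C)COCOC
F11 | step 16 | (Z)-enal C9,C1-diol | O=C/C=C(/C)[C@@H](OC(C)=O)[C@@H]1OC(=O)[C@@H](P(=O)(OCC)OCC)[C@@H]1[C@@H](OC(C)=O)[C@H](O)C(=C)CO
F12 | step 16 | (Z)-enal C1 allylic chloride | O=C/C=C(/C)[C@@H](OC(C)=O)[C@@H]1OC(=O)[C@@H](P(=O)(OCC)OCC)[C@@H]1[C@@H](OC(C)=O)[C@H](O)C(=C)CCl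
F13 | step 16 | (Z)-enal C9 (R)-2-methylbutanoate allylic chloride | O=C/C=C(/C)[C@@H](OC(C)=O)[C@@H]1OC(=O)[C@@H](P(=O)(OCC)OCC)[C@@H]1[C@@H](OC(C)=O)[C@H](OC(=O)[C@H](C)CC)C(=C)CCl
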